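Everything rests on disconnecting the C3–C4 bond of the pyran ring (the CH2–CH2 link between the C2 stereocentre and benzylic C4) and placing an NH between these carbons, which leads back to a seven-membered 2-aryl-2,3,4,5-tetrahydro-1,4-benzoxazepine. In the key step this secondary amine is converted into an isodiazene that expels N2; the benzylic radical at C4 and the primary radical at C3 recombine, so the oxazepine contracts to the chroman in one operation and two carbons of like (electrophilic) polarity are joined. The step exploits the benzylic nature of C4 and leaves the O1–C2 stereocentre, set earlier by asymmetric ketone reduction and Mitsunobu inversion, untouched.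

Key step: step 5

Remark: C2 keeps the same spatial arrangement from 5 to 11; its descriptor reads R while C3 carries nitrogen and S in the target only because CH2N outranks the aryl group and CH2C does not. Compounds 1 and 4 and the anomeric amide of step 5 are taken as purchasable.

Step 1
Reactants: 1 2-bromo-1-(3,4,5-trimethoxyphenyl)ethan-1-one
Product: 2 2-azido-1-(3,4,5-trimethoxyphenyl)ethan-1-one
Conditions: NaN3, acetone/H2O, 0 °C to rt
Reagents that add atoms: sodium azide, [Na+].[N-]=[N+]=[N-]
Why: SN2 displacement of the activated phenacyl bromide by azide should be fast and clean at room temperature under neutral conditions that spare the base-sensitive α-azido ketone.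

Step 2
Reactants: 2 2-azido-1-(3,4,5-trimethoxyphenyl)ethan-1-one
Product: 3 (1S)-2-azido-1-(3,4,5-trimethoxyphenyl)ethan-1-ol
Conditions: RuCl[(R,R)-TsDPEN](p-cymene) (cat.), HCO2H/Et3N (5:2), DMF, rt
Reagents that add atoms: none
Why: Noyori asymmetric transfer hydrogenation, in which the Ru–H/N–H catalyst should deliver hydride to one ketone face under CH/π control by the aryl group, so that the (R,R)-ligand sets the carbinol centre as S (the azidomethyl group changes only the CIP ranking, not the facial sense) while the azide is inert.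

Step 3
Reactants: 3 (1S)-2-azido-1-(3,4,5-trimethoxyphenyl)ethan-1-ol; 4 2-hydroxy-3,4-dimethoxybenzaldehyde
Product: 5 2-[(1R)-2-azido-1-(3,4,5-trimethoxyphenyl)ethoxy]-3,4-dimethoxybenzaldehyde
Conditions: PPh3, DIAD, THF, 0 °C to rt (betaine pre-formed at 0 °C, then 4, then 3)
Reagents that add atoms: none
Why: Mitsunobu etherification in which the phenoxide of 4 should displace the oxyphosphonium of 3 by SN2 with inversion (S to R), the electron-withdrawing β-azide and the two meta-methoxy groups disfavouring benzylic ionisation and the pre-formed PPh3–DIAD betaine keeping free phosphine away from the azide.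

Step 4
Reactants: 5 2-[(1R)-2-azido-1-(3,4,5-trimethoxyphenyl)ethoxy]-3,4-dimethoxybenzaldehyde
Product: 8 (2R)-8,9-dimethoxy-2-(3,4,5-trimethoxyphenyl)-2,3,4,5-tetrahydro-1,4-benzoxazepine, via iminophosphorane 6 (not isolated), via cyclic imine 7 (not isolated)
Conditions: PPh3, THF, rt to 60 °C; then NaBH4, MeOH, 0 °C
Reagents that add atoms: none
Why: Staudinger reaction of the azide gives an iminophosphorane that should close the seven-membered ring on the neighbouring aldehyde by intramolecular aza-Wittig reaction, and borohydride then reduces the cyclic aldimine, the C2 stereocentre taking no part.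

Step 5
Reactants: 8 (2R)-8,9-dimethoxy-2-(3,4,5-trimethoxyphenyl)-2,3,4,5-tetrahydro-1,4-benzoxazepine
Product: 11 (2S)-7,8,3',4',5'-pentamethoxyflavan, via N-amido hydrazine adduct 9 (not isolated), via isodiazene 10 (not isolated)
Conditions: N-(benzyloxy)-N-(pivaloyloxy)-4-(trifluoromethyl)benzamide (1.5 equiv), THF, 45 °C
Reagents that add atoms: none
Why: The amine attacks the amide nitrogen of the anomeric amide with loss of pivalate, the resulting N-alkoxy hydrazide 9 expels benzyl 4-(trifluoromethyl)benzoate to give isodiazene 10, and 10 extrudes N2 to a short-lived singlet 1,6-diradical (benzylic radical at the former C5, primary radical at the former C3) that recombines to the C3–C4 bond of the chroman. The closest known reaction type is the nitrogen deletion of secondary amines with anomeric amides, which is established for benzylic cyclic amines with ring contraction. The six-membered pyran ring is closed by intramolecular radical–radical recombination of the tethered diradical, a net seven-to-six ring contraction. No new stereocentre is formed; C2 is not a radical centre and should keep its configuration, the descriptor changing from R to S by CIP ranking alone. The step needs recombination to outrun fragmentation of the C2–O1 bond (to a styrene and an o-quinone methide, which could erode the enantiomeric purity) and hydrogen abstraction from solvent; the tether holding both radicals in one molecule and the benzylic stabilisation at C4 should secure this.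

Compound list
1 | 2-bromo-1-(3,4,5-trimethoxyphenyl)ethan-1-one | COc1cc(C(=O)CBr)cc(OC)c1OC | starting material
2 | 2-azido-1-(3,4,5-trimethoxyphenyl)ethan-1-one | COc1cc(C(=O)CN=[N+]=[N-])cc(OC)c1OC | intermediate
3 | (1S)-2-azido-1-(3,4,5-trimethoxyphenyl)ethan-1-ol | COc1cc([C@H](O)CN=[N+]=[N-])cc(OC)c1OC | intermediate
4 | 2-hydroxy-3,4-dimethoxybenzaldehyde | COc1ccc(C=O)c(O)c1OC | starting material
5 | 2-[(1R)-2-azido-1-(3,4,5-trimethoxyphenyl)ethoxy]-3,4-dimethoxybenzaldehyde | COc1cc([C@H](CN=[N+]=[N-])Oc2c(C=O)ccc(OC)c2OC)cc(OC)c1OC | intermediate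
6 | 3,4-dimethoxy-2-[(1R)-2-[(triphenyl-λ5-phosphanylidene)amino]-1-(3,4,5-trimethoxyphenyl)ethoxy]benzaldehyde (iminophosphorane) | COc1cc([C@H](CN=P(c2ccccc2)(c2ccccc2)c2ccccc2)Oc2c(C=O)ccc(OC)c2OC)cc(OC)c1OC | intermediate (not isolated)
7 | (2R)-8,9-dimethoxy-2-(3,4,5-trimethoxyphenyl)-2,3-dihydro-1,4-benzoxazepine (cyclic imine) | COc1cc([C@@H]2CN=Cc3ccc(OC)c(OC)c3O2)cc(OC)c1OC | intermediate (not isolated)
8 | (2R)-8,9-dimethoxy-2-(3,4,5-trimethoxyphenyl)-2,3,4,5-tetrahydro-1,4-benzoxazepine | COc1cc([C@@H]2CNCc3ccc(OC)c(OC)c3O2)cc(OC)c1OC | intermediate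
9 | N-(benzyloxy)-N-[(2R)-8,9-dimethoxy-2-(3,4,5-trimethoxyphenyl)-2,3-dihydro-1,4-benzoxazepin-4(5H)-yl]-4-(trifluoromethyl)benzamide | COc1cc([C@@H]2CN(N(OCc3ccccc3)C(=O)c3ccc(C(F)(F)F)cc3)Cc3ccc(OC)c(OC)c3O2)cc(OC)c1OC | intermediate (not isolated)
10 | isodiazene (1,1-diazene) at N4 of (2R)-8,9-dimethoxy-2-(3,4,5-trimethoxyphenyl)-2,3,4,5-tetrahydro-1,4-benzoxazepine | COc1cc([C@@H]2C[N+](=[N-])Cc3ccc(OC)c(OC)c3O2)cc(OC)c1OC | intermediate (not isolated)
11 | (2S)-7,8,3',4',5'-pentamethoxyflavan [(2S)-7,8-dimethoxy-2-(3,4,5-trimethoxyphenyl)chromane] | COc1cc([C@@H]2CCc3ccc(OC)c(OC)c3O2)cc(OC)c1OC | target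

Total step count: 5
Longest linear sequence: 5 steps (1 to 11)

Steps most likely to fail

Step 5. The anomeric amide may acylate the amine instead of transferring nitrogen, or the diradical may fragment at the C2–O1 bond or abstract hydrogen before it recombines. The fallback sets out from 8 and builds the N–N unit stepwise with isolable intermediates, so that the extrusion can be triggered without an acylating reagent and well below 45 °C. Nitrosation of 8 (t-BuONO, CH2Cl2, rt) should give (2R)-8,9-dimethoxy-4-nitroso-2-(3,4,5-trimethoxyphenyl)-2,3,4,5-tetrahydro-1,4-benzoxazepine F1. Reduction (Zn, AcOH, 0 °C) should give the 1,1-dialkylhydrazine (2R)-8,9-dimethoxy-2-(3,4,5-trimethoxyphenyl)-2,3-dihydro-1,4-benzoxazepin-4(5H)-amine F2. Oxidation of F2 (yellow HgO, EtOH, or PhI(OAc)2 at low temperature) should regenerate isodiazene 10, where the fallback rejoins the route and proceeds to 11.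

Step 3. Partial ionisation at the benzylic carbon would erode the inversion, phosphine may be consumed by the azide, and the hindered, hydrogen-bonded phenol may couple sluggishly. The fallback sets out from 2 and makes the aryl ether bond on the arene side, so that the carbinol centre is never substituted. Transfer hydrogenation of 2 with the (S,S)-TsDPEN catalyst should give (1R)-2-azido-1-(3,4,5-trimethoxyphenyl)ethan-1-ol F3. Hydrogenation (H2, Pd/C, MeOH) should give (1R)-2-amino-1-(3,4,5-trimethoxyphenyl)ethan-1-ol F4. Condensation with purchased 2-bromo-3,4-dimethoxybenzaldehyde F5 should give (1R)-2-{[(E)-(2-bromo-3,4-dimethoxyphenyl)methylidene]amino}-1-(3,4,5-trimethoxyphenyl)ethan-1-ol F6, and NaBH4 reduction should give (1R)-2-{[(2-bromo-3,4-dimethoxyphenyl)methyl]amino}-1-(3,4,5-trimethoxyphenyl)ethan-1-ol F7. Intramolecular Ullmann O-arylation of F7 (CuI, 3,4,7,8-tetramethyl-1,10-phenanthroline, Cs2CO3, toluene, 110 °C, dilute) should close the seven-membered ring with retention. The fallback rejoins the route at 8 and so also bypasses step 4.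

Step 4. Intermolecular imine formation (oligomers) may compete with the seven-membered aza-Wittig closure, or the iminophosphorane may hydrolyse before it cyclises. The fallback sets out from 5 and closes the ring by N-alkylation instead of C=N formation. NaBH4 reduction of the aldehyde should give {2-[(1R)-2-azido-1-(3,4,5-trimethoxyphenyl)ethoxy]-3,4-dimethoxyphenyl}methanol F8. SOCl2 (CH2Cl2, 0 °C) should give 2-[(1R)-2-azido-1-(3,4,5-trimethoxyphenyl)ethoxy]-1-(chloromethyl)-3,4-dimethoxybenzene F9. Staudinger reduction (PPh3, THF, then H2O) should pass through the iminophosphorane N-{(2R)-2-[6-(chloromethyl)-2,3-dimethoxyphenoxy]-2-(3,4,5-trimethoxyphenyl)ethyl}-P,P,P-triphenylphosphine imide F10 to the amino chloride (2R)-2-[6-(chloromethyl)-2,3-dimethoxyphenoxy]-2-(3,4,5-trimethoxyphenyl)ethan-1-amine F11. F11 should cyclise by 7-exo-tet SN2 (K2CO3, MeCN, high dilution), and the fallback rejoins the route at 8.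

Further compounds
F1 | step 5 | (2R)-8,9-dimethoxy-4-nitroso-2-(3,4,5-trimethoxyphenyl)-2,3,4,5-tetrahydro-1,4-benzoxazepine | COc1cc([C@@H]2CN(N=O)Cc3ccc(OC)c(OC)c3O2)cc(OC)c1OC
F2 | step 5 | (2R)-8,9-dimethoxy-2-(3,4,5-trimethoxyphenyl)-2,3-dihydro-1,4-benzoxazepin-4(5H)-amine | COc1cc([C@@H]2CN(N)Cc3ccc(OC)c(OC)c3O2)cc(OC)c1OC
F3 | step 3 | (1R)-2-azido-1-(3,4,5-trimethoxyphenyl)ethan-1-ol | COc1cc([C@@H](O)CN=[N+]=[N-])cc(OC)c1OC
F4 | step 3 | (1R)-2-amino-1-(3,4,5-trimethoxyphenyl)ethan-1-ol | COc1cc([C@@H](O)CN)cc(OC)c1OC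
F5 | step 3 | 2-bromo-3,4-dimethoxybenzaldehyde (purchased) | COc1ccc(C=O)c(Br)c1OC
F6 | step 3 | (1R)-2-{[(E)-(2-bromo-3,4-dimethoxyphenyl)methylidene]amino}-1-(3,4,5-trimethoxyphenyl)ethan-1-ol | COc1cc([C@@H](O)C/N=C/c2ccc(OC)c(OC)c2Br)cc(OC)c1OC
F7 | step 3 | (1R)-2-{[(2-bromo-3,4-dimethoxyphenyl)methyl]amino}-1-(3,4,5-trimethoxyphenyl)ethan-1-ol | COc1cc([C@@H](O)CNCc2ccc(OC)c(OC)c2Br)cc(OC)c1OC
F8 | step 4 | {2-[(1R)-2-azido-1-(3,4,5-trimethoxyphenyl)ethoxy]-3,4-dimethoxyphenyl}methanol | COc1cc([C@H](CN=[N+]=[N-])Oc2c(CO)ccc(OC)c2OC)cc(OC)c1OC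
F9 | step 4 | 2-[(1R)-2-azido-1-(3,4,5-trimethoxyphenyl)ethoxy]-1-(chloromethyl)-3,4-dimethoxybenzene | COc1cc([C@H](CN=[N+]=[N-])Oc2c(CCl)ccc(OC)c2OC)cc(OC)c1OC
F10 | step 4 | N-{(2R)-2-[6-(chloromethyl)-2,3-dimethoxyphenoxy]-2-(3,4,5-trimethoxyphenyl)ethyl}-P,P,P-triphenylphosphine imide | COc1cc([C@H](CN=P(c2ccccc2)(c2ccccc2)c2ccccc2)Oc2c(CCl)ccc(OC)c2OC)cc(OC)c1OC
F11 | step 4 | (2R)-2-[6-(chloromethyl)-2,3-dimethoxyphenoxy]-2-(3,4,5-trimethoxyphenyl)ethan-1-amine | COc1cc([C@H](CN)Oc2c(CCl)ccc(OC)c2OC)cc(OC)c1OC
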